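The route rests on cutting the piperidine at N1–C6 and C2–C3. Piperidine C2 carries only N1, C3H2 and C8 of flavone ring A, so N1 and C2 map onto a ring A aryl aldimine and C3–C6 onto Danishefsky's diene. One copper-catalysed enantioselective aza-Diels–Alder reaction forms both bonds, closes the piperidine ring and sets the only stereocentre (2R). Its precursor is the E N-tosyl imine of 2,6-bis(benzyloxy)-4-methoxybenzaldehyde. This ring A unit is symmetric about its C1–C4 axis, so either free position can later become C4a when the 4-pyranone ring C is annulated with phenylacetylene and CO.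

Key step: step 4

Assumption: the enantiomer of the planar-chiral P,S ligand is the one whose copper complex leaves the Re face of the imine carbon open (giving 2R); it would be chosen by a trial run.

Step 1
Reactants: 1 2,4,6-trihydroxybenzaldehyde
Product: 2 2,6-dihydroxy-4-methoxybenzaldehyde
Conditions: Me2SO4 (1.0 equiv), K2CO3 (1.0 equiv), acetone, 0 °C to rt
Reagents that add atoms: dimethyl sulfate, COS(=O)(=O)OC
Why: Williamson-type O-methylation with a hard electrophile; the 4-OH, para to the formyl group and outside its hydrogen bond, is the most acidic and accessible phenol, so one equivalent of base should methylate it in preference to the ortho hydroxyls and to ring carbon.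

Step 2
Reactants: 2 2,6-dihydroxy-4-methoxybenzaldehyde
Product: 3 2,6-bis(benzyloxy)-4-methoxybenzaldehyde
Conditions: BnBr (2.4 equiv), K2CO3 (3 equiv), DMF, 60 °C
Reagents that add atoms: benzyl bromide, BrCc1ccccc1
Why: Williamson ether synthesis; excess BnBr and K2CO3 in warm DMF should alkylate both remaining ortho phenols and give the symmetric ring A aldehyde.

Step 3
Reactants: 3 2,6-bis(benzyloxy)-4-methoxybenzaldehyde; 4 p-toluenesulfonamide
Product: 5 (E)-N-[2,6-bis(benzyloxy)-4-methoxybenzylidene]-4-methylbenzenesulfonamide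
Conditions: Ti(OEt)4 (2 equiv), toluene, 80 °C
Reagents that add atoms: none
Why: Titanium-alkoxide-mediated dehydrative condensation of an aldehyde with a primary sulfonamide (N-sulfonyl imine formation); Ti(OEt)4 activates the hindered, electron-rich carbonyl and consumes the water, and the aldimine should form as the more stable E isomer.

Step 4
Reactants: 5 (E)-N-[2,6-bis(benzyloxy)-4-methoxybenzylidene]-4-methylbenzenesulfonamide; 6 Danishefsky's diene [(E)-1-methoxy-3-(trimethylsilyloxy)buta-1,3-diene]
Product: 8 (2R)-2-[2,6-bis(benzyloxy)-4-methoxyphenyl]-1-(4-methylphenylsulfonyl)-2,3-dihydropyridin-4(1H)-one, via Mannich adduct 7 (not isolated)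
Conditions: Cu(MeCN)4PF6 (10 mol %), 1-(tert-butylsulfanyl)-2-(diphenylphosphanyl)ferrocene (11 mol %, the enantiomer that gives 2R), CH2Cl2, −20 °C to rt; then TFA (cat.), 0 °C, short
Reagents that add atoms: none
Why: Monovalent copper bearing the P,S ligand binds the sulfonyl imine through nitrogen and a sulfonyl oxygen and activates it for Mukaiyama–Mannich attack by the CH2 terminus (C4) of the silyloxy diene, forming C2–C3 and, after silyl loss, the open-chain β-methoxy enone 7. The sulfonamide nitrogen of 7 then closes the six-membered ring by 6-endo-trig conjugate addition to the methoxy-bearing carbon and β-elimination of methanol (N–C6), completed by the brief acid treatment. The closest known reaction type is the copper/ferrocenyl P,S-ligand-catalysed enantioselective aza-Diels–Alder reaction of N-sulfonyl aryl aldimines with Danishefsky's diene, applied here to a more electron-rich aryl group with two ortho substituents. The C2 stereocentre is fixed in the Mannich event by the planar-chiral ligand, which should leave only the Re face of the chelated E-imine open and so give 2R. The step needs enantiofacial selectivity and a catalysed path that outruns the racemic background, and the substrate helps on both counts: the aldimine is a single E isomer, the three alkoxy donors make the uncatalysed addition slow, and the symmetric aryl group removes any regiochemical or rotameric ambiguity. Regiochemistry within the diene is dictated by its polarisation, the silyl enol ether terminus being its only nucleophilic carbon.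

Step 5
Reactants: 8 (2R)-2-[2,6-bis(benzyloxy)-4-methoxyphenyl]-1-(4-methylphenylsulfonyl)-2,3-dihydropyridin-4(1H)-one
Product: 10 (2R)-2-[2,6-bis(benzyloxy)-4-methoxyphenyl]-1-(4-methylphenylsulfonyl)-1,2,3,6-tetrahydropyridin-4-yl trifluoromethanesulfonate, via lithium enolate 9 (not isolated)
Conditions: LiBH(s-Bu)3 (1.1 equiv), THF, −78 °C; then N-(5-chloropyridin-2-yl)triflimide, −78 to −20 °C
Reagents that add atoms: N-(5-chloropyridin-2-yl)bis(trifluoromethanesulfonyl)imide, FC(F)(F)S(=O)(=O)N(c1ccc(Cl)cn1)S(=O)(=O)C(F)(F)F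
Why: Conjugate (1,4) hydride reduction of the vinylogous sulfonamide by the bulky borohydride gives the C4–C5 enolate regiospecifically, and O-triflation at low temperature by the reactive N-pyridyl triflimide traps it as the enol triflate before β-elimination of the sulfonamide can set in; C2 is not touched.

Step 6
Reactants: 10 (2R)-2-[2,6-bis(benzyloxy)-4-methoxyphenyl]-1-(4-methylphenylsulfonyl)-1,2,3,6-tetrahydropyridin-4-yl trifluoromethanesulfonate
Product: 11 (2R)-2-[2,6-bis(benzyloxy)-4-methoxyphenyl]-1-(4-methylphenylsulfonyl)-1,2,3,6-tetrahydropyridine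
Conditions: Pd(OAc)2 (5 mol %), PPh3 (10 mol %), HCO2H, Et3N, DMF, 60 °C
Reagents that add atoms: none
Why: Palladium-catalysed formate reduction of an enol triflate; zerovalent palladium inserts into the C4–OTf bond, formate exchanges for triflate and decarboxylates, and C–H reductive elimination leaves the C4=C5 alkene, removing the C4 oxygen under conditions that spare the benzyl ethers and the sulfonamide.

Step 7
Reactants: 11 (2R)-2-[2,6-bis(benzyloxy)-4-methoxyphenyl]-1-(4-methylphenylsulfonyl)-1,2,3,6-tetrahydropyridine
Product: 13 tert-butyl (2R)-2-[2,6-bis(benzyloxy)-4-methoxyphenyl]-3,6-dihydropyridine-1(2H)-carboxylate, via free amine 12 (not isolated)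
Conditions: SmI2 (6 equiv), Et3N, H2O, THF, rt; then crude amine, Boc2O, Et3N, CH2Cl2, rt to 40 °C
Reagents that add atoms: di-tert-butyl dicarbonate, CC(C)(C)OC(=O)OC(=O)OC(C)(C)C
Why: Single-electron reductive N–S cleavage of an arenesulfonamide by SmI2 activated with amine and water should be fast at rt and spare the aryl benzyl ethers, the isolated alkene and the C2–N bond, and the liberated secondary amine is then acylated by Boc2O (carbamate formation) while the phenols are still protected.

Step 8
Reactants: 13 tert-butyl (2R)-2-[2,6-bis(benzyloxy)-4-methoxyphenyl]-3,6-dihydropyridine-1(2H)-carboxylate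
Product: 14 tert-butyl (2R)-2-(2,6-dihydroxy-4-methoxyphenyl)piperidine-1-carboxylate
Conditions: H2 (1 atm), Pd/C (10% palladium on carbon), EtOAc–MeOH, rt
Reagents that add atoms: none
Why: Heterogeneous catalytic hydrogenation saturates the C4=C5 alkene and hydrogenolyses both O-benzyl ethers in one neutral operation, while the carbamate-bearing benzylic C2–N bond, shielded by two ortho substituents, should persist.

Step 9
Reactants: 14 tert-butyl (2R)-2-(2,6-dihydroxy-4-methoxyphenyl)piperidine-1-carboxylate
Product: 15 tert-butyl (2R)-2-(2,6-dihydroxy-3-iodo-4-methoxyphenyl)piperidine-1-carboxylate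
Conditions: NIS (1.0 equiv), MeCN, −30 to 0 °C, dark
Reagents that add atoms: N-iodosuccinimide, O=C1CCC(=O)N1I
Why: Electrophilic aromatic iodination; the two free ring positions are equivalent by rotation about the aryl–C2 bond and each is ortho or para to all three oxygen substituents, so one equivalent of NIS at low temperature under neutral conditions should give a single mono-iodide.

Step 10
Reactants: 15 tert-butyl (2R)-2-(2,6-dihydroxy-3-iodo-4-methoxyphenyl)piperidine-1-carboxylate; 16 phenylacetylene
Product: 18 tert-butyl (2R)-2-(7-hydroxy-5-methoxy-4-oxo-2-phenyl-4H-chromen-8-yl)piperidine-1-carboxylate, via ynone 17 (not isolated)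
Conditions: PdCl2(dppf) (5 mol %), CO (20 bar), Et2NH, 100 °C
Reagents that add atoms: carbon monoxide, [C-]#[O+]
Why: Palladium-catalysed carbonylative Sonogashira coupling of an ortho-iodophenol followed by cyclisation; oxidative addition of zerovalent palladium to the C–I bond, CO insertion and alkynylation give the ortho-hydroxyaryl ynone, which in Et2NH closes by 6-endo oxa-Michael attack of the adjacent phenol to the 4-pyranone, while the other phenol is para to the ynone and cannot cyclise.

Step 11
Reactants: 18 tert-butyl (2R)-2-(7-hydroxy-5-methoxy-4-oxo-2-phenyl-4H-chromen-8-yl)piperidine-1-carboxylate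
Product: 19 7-hydroxy-5-methoxy-2-phenyl-8-[(2R)-piperidin-2-yl]-4H-chromen-4-one
Conditions: TFA, CH2Cl2, 0 °C to rt; then aq NaHCO3
Reagents that add atoms: none
Why: Acidolysis of the tert-butyl carbamate (loss of 2-methylpropene and CO2) frees the secondary amine; the ammonium ion formed resists ionisation of the benzylic C–N bond, and cold basification gives the free base without touching the flavone or the stereocentre.

Compound list
1 | 2,4,6-trihydroxybenzaldehyde | O=Cc1c(O)cc(O)cc1O | starting material
2 | 2,6-dihydroxy-4-methoxybenzaldehyde | COc1cc(O)c(C=O)c(O)c1 | intermediate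
3 | 2,6-bis(benzyloxy)-4-methoxybenzaldehyde | COc1cc(OCc2ccccc2)c(C=O)c(OCc2ccccc2)c1 | intermediate
4 | p-toluenesulfonamide | Cc1ccc(cc1)S(N)(=O)=O | starting material
5 | (E)-N-[2,6-bis(benzyloxy)-4-methoxybenzylidene]-4-methylbenzenesulfonamide | COc1cc(OCc2ccccc2)c(/C=N/S(=O)(=O)c2ccc(C)cc2)c(OCc2ccccc2)c1 | intermediate
6 | Danishefsky's diene, (E)-1-methoxy-3-(trimethylsilyloxy)buta-1,3-diene | CO/C=C/C(=C)O[Si](C)(C)C | starting material
7 | N-[(1R,4E)-1-[2,6-bis(benzyloxy)-4-methoxyphenyl]-5-methoxy-3-oxopent-4-en-1-yl]-4-methylbenzenesulfonamide (Mannich adduct) | COc1cc(OCc2ccccc2)c([C@@H](CC(=O)/C=C/OC)NS(=O)(=O)c2ccc(C)cc2)c(OCc2ccccc2)c1 | intermediate (not isolated)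
8 | (2R)-2-[2,6-bis(benzyloxy)-4-methoxyphenyl]-1-(4-methylphenylsulfonyl)-2,3-dihydropyridin-4(1H)-one | COc1cc(OCc2ccccc2)c([C@H]2CC(=O)C=CN2S(=O)(=O)c2ccc(C)cc2)c(OCc2ccccc2)c1 | intermediate
9 | lithium (2R)-2-[2,6-bis(benzyloxy)-4-methoxyphenyl]-1-(4-methylphenylsulfonyl)-1,2,3,6-tetrahydropyridin-4-olate | [Li+].COc1cc(OCc2ccccc2)c([C@H]2CC([O-])=CCN2S(=O)(=O)c2ccc(C)cc2)c(OCc2ccccc2)c1 | intermediate (not isolated)
10 | (2R)-2-[2,6-bis(benzyloxy)-4-methoxyphenyl]-1-(4-methylphenylsulfonyl)-1,2,3,6-tetrahydropyridin-4-yl trifluoromethanesulfonate | COc1cc(OCc2ccccc2)c([C@H]2CC(OS(=O)(=O)C(F)(F)F)=CCN2S(=O)(=O)c2ccc(C)cc2)c(OCc2ccccc2)c1 | intermediate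
11 | (2R)-2-[2,6-bis(benzyloxy)-4-methoxyphenyl]-1-(4-methylphenylsulfonyl)-1,2,3,6-tetrahydropyridine | COc1cc(OCc2ccccc2)c([C@H]2CC=CCN2S(=O)(=O)c2ccc(C)cc2)c(OCc2ccccc2)c1 | intermediate
12 | (2R)-2-[2,6-bis(benzyloxy)-4-methoxyphenyl]-1,2,3,6-tetrahydropyridine | COc1cc(OCc2ccccc2)c([C@H]2CC=CCN2)c(OCc2ccccc2)c1 | intermediate (not isolated)
13 | tert-butyl (2R)-2-[2,6-bis(benzyloxy)-4-methoxyphenyl]-3,6-dihydropyridine-1(2H)-carboxylate | COc1cc(OCc2ccccc2)c([C@H]2CC=CCN2C(=O)OC(C)(C)C)c(OCc2ccccc2)c1 | intermediate
14 | tert-butyl (2R)-2-(2,6-dihydroxy-4-methoxyphenyl)piperidine-1-carboxylate | COc1cc(O)c([C@H]2CCCCN2C(=O)OC(C)(C)C)c(O)c1 | intermediate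
15 | tert-butyl (2R)-2-(2,6-dihydroxy-3-iodo-4-methoxyphenyl)piperidine-1-carboxylate | COc1cc(O)c([C@H]2CCCCN2C(=O)OC(C)(C)C)c(O)c1I | intermediate
16 | phenylacetylene | C#Cc1ccccc1 | starting material
17 | tert-butyl (2R)-2-[2,6-dihydroxy-4-methoxy-3-(3-phenylprop-2-ynoyl)phenyl]piperidine-1-carboxylate (ynone) | COc1cc(O)c([C@H]2CCCCN2C(=O)OC(C)(C)C)c(O)c1C(=O)C#Cc1ccccc1 | intermediate (not isolated)
18 | tert-butyl (2R)-2-(7-hydroxy-5-methoxy-4-oxo-2-phenyl-4H-chromen-8-yl)piperidine-1-carboxylate | COc1cc(O)c([C@H]2CCCCN2C(=O)OC(C)(C)C)c2oc(-c3ccccc3)cc(=O)c12 | intermediate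
19 | 7-hydroxy-5-methoxy-2-phenyl-8-[(2R)-piperidin-2-yl]-4H-chromen-4-one | COc1cc(O)c([C@H]2CCCCN2)c2oc(-c3ccccc3)cc(=O)c12 | target

Total step count: 11 steps.
Longest linear sequence: 11 steps (1 to 19; the route is fully linear).

Steps most likely to fail

Step 4. The imine carbon is deactivated by three alkoxy donors and flanked by two ortho substituents, so diene addition may be too slow for the copper catalyst to turn over. The benzyloxy oxygens may also compete for copper and blur facial discrimination, and acid-promoted reversible opening at the benzylic C2–N bond during ring closure may erode the enantiomeric purity. The fallback replaces catalyst control by a stoichiometric sulfinyl auxiliary while forming the same bonds. It sets out from aldehyde 3, which is condensed with (R)-2-methylpropane-2-sulfinamide (Ti(OEt)4, THF) to give the N-sulfinyl imine F1. TMSOTf-promoted Mukaiyama–Mannich addition of diene 6 (CH2Cl2, −78 °C) should give the N-sulfinyl Mannich adduct F2, whose diastereomers can be separated. Brief HCl in MeOH at 0 °C followed by NaHCO3 removes the sulfinyl group and closes the ring to the N–H dihydropyridone F3, and Boc2O with DMAP gives the N-Boc dihydropyridone F4. LiBH(s-Bu)3 followed by N-(5-chloropyridin-2-yl)triflimide gives, through the lithium enolate F5, the N-Boc enol triflate F6. The palladium/formate reduction used in step 6 then delivers 13, where the route is rejoined, so that steps 5 to 7 are replaced. The (R)-sulfinamide is drawn on the expectation of an open, Lewis-acid-bound transition state; its antipode would be taken if a trial shows the opposite sense.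

Step 10. Oxidative addition into the hindered, electron-rich C–I bond may be slow, so that hydrodeiodination, non-carbonylative alkynylation with closure to a 2-phenylbenzofuran, or 5-exo closure to an aurone competes with the carbonylative 6-endo annulation. The fallback is the classical chalcone route, which brings in the carbonyl carbon as an acetyl group and needs no CO. It sets out from iodide 15, which undergoes Stille coupling with tributyl(1-ethoxyvinyl)stannane (Pd(PPh3)4, toluene, 90 °C) to give the enol ether F7. Dilute aqueous HCl in THF at 0 °C hydrolyses this to the ortho-hydroxyacetophenone F8. Claisen–Schmidt condensation with benzaldehyde (KOH, EtOH, rt) should give the 2'-hydroxychalcone F9, and oxidative cyclisation (I2 cat., DMSO, 110 °C) closes the pyranone to 18, where the route is rejoined. Any Boc loss in this last operation only anticipates step 11. Should oxidative addition itself be limiting, the formylation sequence given under step 9 reaches 17 without palladium.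

Step 9. The mono-iodide remains strongly activated, so mono-selectivity may be lost to a second iodination, and the electron-rich aryl iodide may undergo protodeiodination on handling. The fallback installs a deactivating formyl group in place of iodine, so that substitution stops after one event and neither a halide nor palladium is needed. It sets out from resorcinol 14, which undergoes magnesium-mediated ortho-formylation (MgCl2, Et3N, paraformaldehyde, MeCN, reflux) to give the salicylaldehyde F10. Addition of excess lithium phenylacetylide F11 (from 16 and n-BuLi, THF, −78 to 0 °C) should give the propargylic alcohol F12 as a mixture of carbinol epimers. MnO2 (CH2Cl2, rt) oxidises both epimers to ynone 17, isolated in this variant, which closes to 18 on warming in Et2NH/EtOH. The route is rejoined at 18, and steps 9 and 10 are both bypassed.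

Further compounds
F1 | step 4 | (R)-N-[(E)-2,6-bis(benzyloxy)-4-methoxybenzylidene]-2-methylpropane-2-sulfinamide | COc1cc(OCc2ccccc2)c(/C=N/[S@](=O)C(C)(C)C)c(OCc2ccccc2)c1
F2 | step 4 | (R)-N-[(1R,4E)-1-[2,6-bis(benzyloxy)-4-methoxyphenyl]-5-methoxy-3-oxopent-4-en-1-yl]-2-methylpropane-2-sulfinamide | COc1cc(OCc2ccccc2)c([C@@H](CC(=O)/C=C/OC)N[S@](=O)C(C)(C)C)c(OCc2ccccc2)c1
F3 | step 4 | (2R)-2-[2,6-bis(benzyloxy)-4-methoxyphenyl]-2,3-dihydropyridin-4(1H)-one | COc1cc(OCc2ccccc2)c([C@H]2CC(=O)C=CN2)c(OCc2ccccc2)c1
F4 | step 4 | tert-butyl (2R)-2-[2,6-bis(benzyloxy)-4-methoxyphenyl]-4-oxo-3,4-dihydropyridine-1(2H)-carboxylate | COc1cc(OCc2ccccc2)c([C@H]2CC(=O)C=CN2C(=O)OC(C)(C)C)c(OCc2ccccc2)c1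
F5 | step 4 | lithium (2R)-2-[2,6-bis(benzyloxy)-4-methoxyphenyl]-1-(tert-butoxycarbonyl)-1,2,3,6-tetrahydropyridin-4-olate | [Li+].COc1cc(OCc2ccccc2)c([C@H]2CC([O-])=CCN2C(=O)OC(C)(C)C)c(OCc2ccccc2)c1
F6 | step 4 | tert-butyl (2R)-2-[2,6-bis(benzyloxy)-4-methoxyphenyl]-4-(trifluoromethanesulfonyloxy)-3,6-dihydropyridine-1(2H)-carboxylate | COc1cc(OCc2ccccc2)c([C@H]2CC(OS(=O)(=O)C(F)(F)F)=CCN2C(=O)OC(C)(C)C)c(OCc2ccccc2)c1
F7 | step 10 | tert-butyl (2R)-2-[3-(1-ethoxyethenyl)-2,6-dihydroxy-4-methoxyphenyl]piperidine-1-carboxylate | COc1cc(O)c([C@H]2CCCCN2C(=O)OC(C)(C)C)c(O)c1C(=C)OCC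
F8 | step 10 | tert-butyl (2R)-2-(3-acetyl-2,6-dihydroxy-4-methoxyphenyl)piperidine-1-carboxylate | COc1cc(O)c([C@H]2CCCCN2C(=O)OC(C)(C)C)c(O)c1C(C)=O
F9 | step 10 | tert-butyl (2R)-2-{2,6-dihydroxy-4-methoxy-3-[(2E)-3-phenylprop-2-enoyl]phenyl}piperidine-1-carboxylate | COc1cc(O)c([C@H]2CCCCN2C(=O)OC(C)(C)C)c(O)c1C(=O)/C=C/c1ccccc1
F10 | step 9 | tert-butyl (2R)-2-(3-formyl-2,6-dihydroxy-4-methoxyphenyl)piperidine-1-carboxylate | COc1cc(O)c([C@H]2CCCCN2C(=O)OC(C)(C)C)c(O)c1C=O
F11 | step 9 | lithium phenylacetylide | [Li+].[C-]#Cc1ccccc1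
F12 | step 9 | tert-butyl (2R)-2-[2,6-dihydroxy-3-(1-hydroxy-3-phenylprop-2-yn-1-yl)-4-methoxyphenyl]piperidine-1-carboxylate (both carbinol epimers) | COc1cc(O)c([C@H]2CCCCN2C(=O)OC(C)(C)C)c(O)c1C(O)C#Cc1ccccc1
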